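**Retrosynthetic overview**

- The target is a homo-dimer of one 2,3-cis flavan-3,4-diol. Cutting the C4(upper)–C6(lower) bond and returning the lower 4β-OH gives a single unprotected monomer, (2R,3R,4R)-melacacidin. In one aqueous acid step it serves as electrophile (C4 p-quinone methide) and nucleophile (C6), and both C4 centres are set there.
- Melacacidin comes from the achiral flavonol melanoxetin by one all-cis asymmetric hydrogenation (C2, C3 and C4 at once) under transient silyl protection.
- Melanoxetin comes from its tetramethyl ether (BBr3).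
- Ring C of the flavonol is closed from a 2'-hydroxychalcone by phenoxide 6-endo oxidative cyclisation (chalcone → dihydroflavonol → flavonol, the plant order), in the same pot as the aldol condensation of the acetophenone with veratraldehyde.
- Ring order: rings A and B are bought; ring C of the monomer closes in step 1; the second ring C arrives with the second monomer when the interflavan bond forms in step 4.

Assumption: 1-(2-hydroxy-3,4-dimethoxyphenyl)ethanone (compound 1) is bought as a catalogue item; the target is read as epimesquitol-(4β→6)-epimesquitol-4β-ol, upper unit (2R,3R,4S), lower unit (2R,3R,4S).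

**Step 1**
Reactants: 1 1-(2-hydroxy-3,4-dimethoxyphenyl)ethanone; 2 3,4-dimethoxybenzaldehyde (veratraldehyde)
Product: 5 2-(3,4-dimethoxyphenyl)-3-hydroxy-7,8-dimethoxy-4H-chromen-4-one, via chalcone 3 (not isolated), via racemic trans-dihydroflavonol 4 (not isolated)
Conditions: KOH (5 equiv), EtOH, rt, 24 h; then aq. NaOH, 30% H2O2 (3 equiv), 0 °C → rt, 4 h; HCl to pH 3
Reagents that add atoms: hydrogen peroxide (OO)
Why: Claisen–Schmidt condensation gives the 2'-hydroxychalcone, and its alkaline-peroxide Algar–Flynn–Oyamada oxidative cyclisation (6-endo attack of the 2'-phenoxide on the β-carbon, favoured because C6' is unsubstituted) closes ring C and oxidises the transient trans-dihydroflavonol to the achiral flavonol, so no stereocentre needs control here.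

**Step 2**
Reactants: 5 2-(3,4-dimethoxyphenyl)-3-hydroxy-7,8-dimethoxy-4H-chromen-4-one
Product: 6 melanoxetin (2-(3,4-dihydroxyphenyl)-3,7,8-trihydroxy-4H-chromen-4-one)
Conditions: BBr3 (10 equiv), CH2Cl2, −78 °C → rt, 24 h; then ice-water
Reagents that add atoms: none
Why: Lewis-acid aryl methyl ether cleavage (BBr3 demethylation) is done on the robust, achiral flavonol so that all four ethers are removed before any acid-sensitive stereocentre exists.

**Step 3**
Reactants: 6 melanoxetin
Product: 9 (2R,3R,4R)-melacacidin, via pentasilyl ether 7 (not isolated), via silylated melacacidin 8 (not isolated)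
Conditions: (Me3Si)2NH (neat), cat. (NH4)2SO4, reflux, then evaporate; [Ru(cod)(2-methylallyl)2] (5 mol %), (R,R)-SINpEt·HBF4 (10 mol %), KOtBu (15 mol %), H2 (100 bar), n-hexane, 40 °C; then MeOH, cat. PPTS, 0 °C; crystallise from water
Reagents that add atoms: none
Why: Proposed new method: the ruthenium bis(N-heterocyclic carbene) catalyst formed in situ is known to hydrogenate the pyranone C2=C3 bond of flavones enantioselectively and then the C4 carbonyl cis-selectively (closest known reaction type: asymmetric hydrogenation of flavones and chromones to flavanones and cis-flavan-4-ols); on the tetrasubstituted 3-silyloxy enone 7, syn delivery of H2 to the C2-Si/C3-Re face must place the C2 aryl and C3 oxygen cis and fixes both as R, carbonyl reduction from the same open face gives 4R (the C4 outcome is immaterial because step 4 re-sets it), the silyl ethers keep the polyphenol soluble in hexane and off the metal, and mild methanolysis then frees 9 without exposing the benzylic C4–OH to strong acid or hydrogenolysis.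

**Step 4**
Reactants: 9 (2R,3R,4R)-melacacidin (two molecules)
Product: 12 epimesquitol-(4β→6)-epimesquitol-4β-ol (target), via quinone methide 10 (not isolated), via isomelacacidin 11 (not isolated)
Conditions: 0.1 M HCl in degassed H2O, 0.15 M in 9, Ar, 30 °C, stopped at about 40% conversion (HPLC); NaOAc to pH 5; Sephadex LH-20 (EtOH), then RP-HPLC; recovered 9/11 recycled
Reagents that add atoms: water (O)
Why: Acid-promoted leucoanthocyanidin self-condensation (Friedel–Crafts alkylation by a p-quinone methide): the C4–OH, para-related to the 7-OH, ionises to 10, water returns on the β-face to give 11, and C6 of 11 (ortho to the 7-OH, para to the ring oxygen, the most nucleophilic and least hindered A-ring carbon) attacks a second 10 irreversibly, again on the β-face anti to the cis 2-aryl and 3-OH groups, so both new C4 centres (4β-aryl and 4β-OH, each 4S and 3,4-trans) are set by substrate control while reversible ether-linked by-products return through 10.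

**Compound list**

1 | 1-(2-hydroxy-3,4-dimethoxyphenyl)ethanone (gallacetophenone 3',4'-dimethyl ether) | CC(=O)c1ccc(OC)c(OC)c1O | starting material
2 | 3,4-dimethoxybenzaldehyde (veratraldehyde) | COc1ccc(C=O)cc1OC | starting material
3 | (E)-1-(2-hydroxy-3,4-dimethoxyphenyl)-3-(3,4-dimethoxyphenyl)prop-2-en-1-one (chalcone) | COc1ccc(/C=C/C(=O)c2ccc(OC)c(OC)c2O)cc1OC | intermediate
4 | rac-(2R,3R)-2-(3,4-dimethoxyphenyl)-3-hydroxy-7,8-dimethoxychroman-4-one (trans; racemate, one enantiomer drawn) | COc1ccc([C@H]2Oc3c(OC)c(OC)ccc3C(=O)[C@@H]2O)cc1OC | intermediate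
5 | 2-(3,4-dimethoxyphenyl)-3-hydroxy-7,8-dimethoxy-4H-chromen-4-one | COc1ccc(-c2oc3c(OC)c(OC)ccc3c(=O)c2O)cc1OC | intermediate
6 | melanoxetin, 2-(3,4-dihydroxyphenyl)-3,7,8-trihydroxy-4H-chromen-4-one | Oc1ccc(-c2oc3c(O)c(O)ccc3c(=O)c2O)cc1O | intermediate
7 | 2-[3,4-bis(trimethylsilyloxy)phenyl]-3,7,8-tris(trimethylsilyloxy)-4H-chromen-4-one | C[Si](C)(C)Oc1ccc(-c2oc3c(O[Si](C)(C)C)c(O[Si](C)(C)C)ccc3c(=O)c2O[Si](C)(C)C)cc1O[Si](C)(C)C | intermediate
8 | (2R,3R,4R)-2-[3,4-bis(trimethylsilyloxy)phenyl]-3,7,8-tris(trimethylsilyloxy)chroman-4-ol | C[Si](C)(C)Oc1ccc2c(c1O[Si](C)(C)C)O[C@H](c1ccc(O[Si](C)(C)C)c(O[Si](C)(C)C)c1)[C@H](O[Si](C)(C)C)[C@@H]2O | intermediate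
9 | melacacidin, (2R,3R,4R)-2-(3,4-dihydroxyphenyl)-3,4-dihydro-2H-chromene-3,4,7,8-tetrol (all-cis) | Oc1ccc2c(c1O)O[C@H](c1ccc(O)c(O)c1)[C@H](O)[C@@H]2O | intermediate
10 | (2R,3R)-2-(3,4-dihydroxyphenyl)-3,8-dihydroxy-2,3-dihydro-7H-chromen-7-one (C4 p-quinone methide) | OC1=C2O[C@H](c3ccc(O)c(O)c3)[C@H](O)C=C2C=CC1=O | intermediate
11 | isomelacacidin, (2R,3R,4S)-2-(3,4-dihydroxyphenyl)-3,4-dihydro-2H-chromene-3,4,7,8-tetrol (2,3-cis-3,4-trans) | Oc1ccc2c(c1O)O[C@H](c1ccc(O)c(O)c1)[C@H](O)[C@H]2O | intermediate
12 | (2R,3R,4S)-2-(3,4-dihydroxyphenyl)-6-[(2R,3R,4S)-2-(3,4-dihydroxyphenyl)-3,7,8-trihydroxy-3,4-dihydro-2H-chromen-4-yl]-3,4-dihydro-2H-chromene-3,4,7,8-tetrol | Oc1ccc([C@H]2Oc3c(ccc(O)c3O)[C@H](c3cc4c(c(O)c3O)O[C@H](c3ccc(O)c(O)c3)[C@H](O)[C@H]4O)[C@H]2O)cc1O | target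

**Step count and risks**

Total step count: 4. Longest linear sequence: 4.

Three steps most likely to fail:

Step 3 is the largest risk. The C2=C3 bond is tetrasubstituted and oxygenated, so conversion, ee and the sense of induction are all unproven. The sense must be checked against natural (−)-melacacidin, and the (S,S)-ligand salt is used if it is reversed; crystallisation of 9 from water is the means to raise ee. The fallback sets out from 6 and comes back at 9. Unprotected 6 is hydrogenated over Raney Ni (EtOH, H2 100 bar, 80 °C), the classical all-cis reduction of flavonols. This gives racemic melacacidin, that is 9 together with its mirror image ent-melacacidin F1. The racemate is resolved by preparative HPLC on a cellulose tris(3,5-dimethylphenylcarbamate) phase, and 9 goes on to step 4.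

Step 4 is the second risk. The pyrogallol-type ring A is only a moderate nucleophile, so ether-linked dimers, the C5-linked regioisomer, trimers and the dimer with a lower 4α-OH can all compete; low conversion with recycling answers only part of this. The fallback sets out from 9 and comes back at 12, and replaces equilibrium self-condensation by a directed coupling. One portion of 9 is thiolysed (BnSH, AcOH, EtOH, 50 °C; capture of 10 by sulfur on the β-face) to 4β-benzylsulfanylepimesquitol F2. A second portion is equilibrated at 2 mM in 0.05 M aqueous HCl, where self-condensation is negligible, and 11 is isolated. F2 is then activated with AgBF4 (THF, 0 °C) in the presence of 11 (4 equiv). The thiophilic silver salt generates the same C4 electrophile irreversibly, the excess nucleophile suppresses oligomers, and the 4β-OH of 11 is carried into 12 unchanged.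

Step 1 is the third risk. The one-pot aldol/oxidative cyclisation can stall at the chalcone, or give aurone or ring-cleavage products with the electron-rich ring B. The fallback sets out from 3 (isolated by omitting the peroxide) and comes back at 5. Chalcone 3 is cyclodehydrogenated with catalytic I2 in DMSO at 130 °C to 7,8,3',4'-tetramethoxyflavone F3. This is epoxidised with dimethyldioxirane in acetone (0 °C → rt) to the flavone 2,3-epoxide F4, which is not isolated and isomerises with catalytic TsOH to flavonol 5.

**Further compounds**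

F1 | step 3 | ent-melacacidin, (2S,3S,4S)-2-(3,4-dihydroxyphenyl)-3,4-dihydro-2H-chromene-3,4,7,8-tetrol | Oc1ccc2c(c1O)O[C@@H](c1ccc(O)c(O)c1)[C@@H](O)[C@H]2O
F2 | step 4 | 4β-benzylsulfanylepimesquitol, (2R,3S,4S)-4-(benzylsulfanyl)-2-(3,4-dihydroxyphenyl)-3,4-dihydro-2H-chromene-3,7,8-triol | Oc1ccc2c(c1O)O[C@H](c1ccc(O)c(O)c1)[C@H](O)[C@H]2SCc1ccccc1
F3 | step 1 | 2-(3,4-dimethoxyphenyl)-7,8-dimethoxy-4H-chromen-4-one (7,8,3',4'-tetramethoxyflavone) | COc1ccc(-c2cc(=O)c3ccc(OC)c(OC)c3o2)cc1OC
F4 | step 1 | 2-(3,4-dimethoxyphenyl)-7,8-dimethoxy-2,3-epoxychroman-4-one (cis-fused flavone 2,3-epoxide; racemate, one enantiomer drawn) | COc1ccc([C@@]23Oc4c(OC)c(OC)ccc4C(=O)[C@@H]2O3)cc1OC
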